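**Retrosynthetic overview**
- **Feature:** ring C has five adjacent C–O carbons and one C–H (C1–O–ring B, C2–H, C3/C4/C5–OH, C6–O–ring D). C3 to C6 with their four oxygens correspond to a squarate. C1 and C2 correspond to a 1-aryloxyvinyl unit that already carries rings A and B. Ring E repeats this pattern.
- **Endgame:** remove 17 benzyl ethers by hydrogenolysis. Trace the ring D C4–OH back to a formyl group (Baeyer–Villiger). Cut the ether between ring C C6–O and ring D C1. This gives an A–B–C phenol and a D–G bromo aldehyde whose formyl group activates the para bromide.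
- **Ring C:** the C2–C3 bond comes from 4π opening and 6π closure of a 4-(1-aryloxyvinyl)-4-silyloxycyclobutenone. That compound is made from dibenzyl squarate and the 1-lithiovinyl ether of the A–B phenol.
- **Ring E:** made the same way from dibenzyl squarate and 1-tert-butoxyvinyllithium. Rings A, B, D, F and G are bought arenes, joined by copper-catalysed or SNAr etherification. Each new phenol oxygen is released from a formyl group.
- **Order of ring formation:** ring C (step 14), then ring E (step 18). All other rings arrive preformed.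

Key step: step 14

**Remarks on the chemistry**
- Rings are lettered A to G from the 2,4,6-trihydroxyphenyl end. In each ring, C1 is the carbon bonded to the ether oxygen that points toward ring A.
- "A–B aryl" means 2,6-bis(benzyloxy)-4-[2,4,6-tris(benzyloxy)phenoxy]phenyl.
- "E–F–G aryl" means 3,4,5-tris(benzyloxy)-2-{3,5-bis(benzyloxy)-4-[3,4,5-tris(benzyloxy)phenoxy]phenoxy}phenyl.
- Assumption: the target is achiral, so only the alkene geometry of some intermediates needs a descriptor. Both cyclobutenones are racemic.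

**Building blocks**

Step 1
Reactants: 1 4-bromo-2,6-difluorobenzaldehyde
Product: 2 4-bromo-2,6-bis(benzyloxy)benzaldehyde
Conditions: BnOH (2.3 equiv), Cs2CO3 (3 equiv), DMF, 90 °C
Reagents that add atoms: benzyl alcohol OCc1ccccc1
Why: Twofold nucleophilic aromatic substitution, in which both fluorides sit ortho to the formyl group and leave far faster than the para bromide, so the bromide is kept for the later ether couplings.

Step 2
Reactants: 1 4-bromo-2,6-difluorobenzaldehyde
Product: 3 2-(benzyloxy)-4-bromo-6-fluorobenzaldehyde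
Conditions: BnOH (1.0 equiv), K2CO3 (1.5 equiv), DMF, 40 °C
Reagents that add atoms: benzyl alcohol OCc1ccccc1
Why: Single nucleophilic aromatic substitution, in which the first benzyloxy donor deactivates the ring so that one equivalent of alcohol should stop at the monoether and leave one ortho fluoride and the para bromide as leaving groups of different kind.

Step 3
Reactants: 4 squaric acid
Product: 5 dibenzyl squarate (3,4-bis(benzyloxy)cyclobut-3-ene-1,2-dione)
Conditions: BnOH (4 equiv), toluene, reflux, Dean–Stark trap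
Reagents that add atoms: benzyl alcohol OCc1ccccc1
Why: Self-catalysed azeotropic esterification of the strongly acidic vinylogous diacid, the usual access to squarate diesters of primary alcohols.

Step 4
Reactants: 6 5-iodo-1,2,3-trimethoxybenzene
Product: 7 5-iodobenzene-1,2,3-triol
Conditions: BBr3 (3.5 equiv), CH2Cl2, −78 °C to rt; then H2O
Reagents that add atoms: none
Why: Lewis acid cleavage of aryl methyl ethers with BBr3, which leaves the aryl iodide untouched.

Step 5
Reactants: 7 5-iodobenzene-1,2,3-triol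
Product: 8 1,2,3-tris(benzyloxy)-5-iodobenzene
Conditions: BnBr (3.5 equiv), K2CO3 (4 equiv), DMF, 50 °C, argon
Reagents that add atoms: benzyl bromide BrCc1ccccc1
Why: Williamson ether synthesis on the three phenols under exclusion of air, giving the ring G electrophile with both positions ortho to iodine free.

**A–B–C line**

Step 6
Reactants: 9 2,4,6-trihydroxybenzaldehyde
Product: 10 2,4,6-tris(benzyloxy)benzaldehyde
Conditions: BnBr (3.5 equiv), K2CO3 (4 equiv), DMF, 70 °C
Reagents that add atoms: benzyl bromide BrCc1ccccc1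
Why: Williamson ether synthesis, in which the formyl group lowers the carbon nucleophilicity of the phloroglucinol ring so O-alkylation prevails, and heat with excess bromide also alkylates the hydrogen-bonded ortho phenols.

Step 7
Reactants: 10 2,4,6-tris(benzyloxy)benzaldehyde
Product: 12 2,4,6-tris(benzyloxy)phenol, via aryl formate 11 (not isolated)
Conditions: mCPBA (1.2 equiv), CH2Cl2, 0 °C to rt; aqueous wash; then K2CO3 (cat.), MeOH–THF, rt, argon
Reagents that add atoms: mCPBA OOC(=O)c1cccc(Cl)c1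
Why: Baeyer–Villiger oxidation, in which the electron-rich aryl group migrates in preference to hydrogen and the resulting formate is removed by base-catalysed methanolysis.

Step 8
Reactants: 12 2,4,6-tris(benzyloxy)phenol; 2 4-bromo-2,6-bis(benzyloxy)benzaldehyde
Product: 13 2,6-bis(benzyloxy)-4-[2,4,6-tris(benzyloxy)phenoxy]benzaldehyde
Conditions: CuI (10 mol %), picolinic acid (20 mol %), K3PO4 (2 equiv), DMSO, 90 °C, argon
Reagents that add atoms: none
Why: Ullmann-type copper-catalysed diaryl ether synthesis with a ligand system suited to di-ortho-substituted phenols, helped by a bromide that has free ortho positions and a para formyl group.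

Step 9
Reactants: 13 2,6-bis(benzyloxy)-4-[2,4,6-tris(benzyloxy)phenoxy]benzaldehyde
Product: 15 2,6-bis(benzyloxy)-4-[2,4,6-tris(benzyloxy)phenoxy]phenol (A–B phenol), via aryl formate 14 (not isolated)
Conditions: mCPBA (1.2 equiv), CH2Cl2, 0 °C to rt; aqueous wash; then K2CO3 (cat.), MeOH–THF, rt, argon
Reagents that add atoms: mCPBA OOC(=O)c1cccc(Cl)c1
Why: Baeyer–Villiger oxidation of a 2,6-dialkoxy-4-aryloxybenzaldehyde followed by formate methanolysis, which turns the activating formyl group into the ring B C4 oxygen.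

Step 10
Reactants: 15 A–B phenol
Product: 16 (E)-1,2-dichlorovinyl ether of the A–B phenol
Conditions: Cl2C=CHCl (2 equiv), K2CO3 (2 equiv), DMF, 70 °C
Reagents that add atoms: trichloroethylene ClC=C(Cl)Cl
Why: Base-induced loss of HCl from trichloroethylene gives a small, very electrophilic chloroalkyne to which even a hindered phenoxide adds in anti fashion, which sets the E geometry.

Step 11
Reactants: 16 (E)-1,2-dichlorovinyl ether of the A–B phenol
Product: 19 ethynyl ether of the A–B phenol, via chloroethynyl ether 17 (not isolated), via lithium acetylide 18 (not isolated)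
Conditions: n-BuLi (2.4 equiv), THF, −78 to −40 °C; then H2O, −78 °C
Reagents that add atoms: none
Why: Vinyl deprotonation with β-elimination of chloride and then chlorine–lithium exchange is the standard dichlorovinyl ether route to ynol ethers, and at −78 °C it is faster than lithiation of benzyl ethers or arene C–H bonds.

Step 12
Reactants: 19 ethynyl ether of the A–B phenol
Product: 20 1-(tributylstannyl)vinyl ether of the A–B phenol
Conditions: Bu3SnH (1.1 equiv), Pd(PPh3)4 (2 mol %), THF, 0 °C to rt; chromatography on Et3N-deactivated silica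
Reagents that add atoms: tributyltin hydride CCCC[SnH](CCCC)CCCC
Why: Palladium-catalysed syn hydrostannation, in which the polarised triple bond of an ynol ether directs tin to the oxygen-bearing carbon and gives an isolable precursor of the vinyl anion.

Step 13
Reactants: 20 1-(tributylstannyl)vinyl ether of the A–B phenol; 5 dibenzyl squarate
Product: 23 racemic 2,3-bis(benzyloxy)-4-(tert-butyldimethylsilyloxy)-4-[1-(A–B aryloxy)vinyl]cyclobut-2-enone, via vinyllithium 21 (not isolated), via lithium carbinolate 22 (not isolated)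
Conditions: n-BuLi (1.0 equiv), THF, −78 °C; cannulate into 5 (1.1 equiv), THF, −78 °C; TBSOTf (1.3 equiv), −78 to −30 °C; Et3N, aq. NaHCO3
Reagents that add atoms: TBSOTf CC(C)(C)[Si](C)(C)OS(=O)(=O)C(F)(F)F
Why: Tin–lithium exchange gives the 1-oxygenated vinyllithium without touching benzylic or aryl C–H bonds, its 1,2-addition to either of the two equivalent squarate carbonyls gives one constitution, and O-silylation of the carbinolate follows in the same flask, so the new quaternary stereocentre forms as a racemate that is erased in step 14.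

Step 14
Reactants: 23 racemic 2,3-bis(benzyloxy)-4-(tert-butyldimethylsilyloxy)-4-[1-(A–B aryloxy)vinyl]cyclobut-2-enone
Product: 26 2,3-bis(benzyloxy)-4-(tert-butyldimethylsilyloxy)-5-(A–B aryloxy)phenol (A–B–C trimer), via dienylketene 24 (not isolated), via cyclohexadienone 25 (not isolated)
Conditions: toluene (0.01 M, degassed, base-washed glassware), 110 °C
Reagents that add atoms: none
Why: Heat breaks the bond between the carbonyl carbon and the sp3 carbon of the four-membered ring in a conrotatory 4π process in which the silyloxy donor turns outward, so the 1-aryloxyvinyl group turns inward and lies cis to the ketene in 24. Disrotatory 6π electrocyclisation of this dienylketene joins the vinyl CH2 carbon (ring C C2) to the ketene carbon (ring C C3) and closes ring C as a six-membered carbocycle, after which enolisation of cyclohexadienone 25 gives the benzene. The closest known reaction type is the thermal ring expansion of squarate-derived 4-alkenyl-4-hydroxy- or 4-silyloxycyclobutenones to hydroquinone derivatives, which accepts 1-alkoxyvinyl groups. No stereocentre is created, and the racemic quaternary carbon of 23 becomes a planar ring atom. The step needs torquoselectivity, which the oxygen donor on the sp3 carbon supplies, and an unambiguous oxygen pattern, which follows from the symmetry of diester 5 in step 13. The ketene oxygen appears as the free C3 phenol while the C6 oxygen remains silylated, so these two para oxygens can be handled separately in steps 15 and 16.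

Step 15
Reactants: 26 A–B–C trimer phenol silyl ether
Product: 27 1,2,3-tris(benzyloxy)-4-(tert-butyldimethylsilyloxy)-5-(A–B aryloxy)benzene
Conditions: BnBr (1.3 equiv), K2CO3 (2 equiv), dry acetone, 50 °C
Reagents that add atoms: benzyl bromide BrCc1ccccc1
Why: Williamson ether synthesis on the only free phenol under anhydrous mild base, which the doubly ortho-flanked aryl silyl ether should survive.

Step 16
Reactants: 27 1,2,3-tris(benzyloxy)-4-(tert-butyldimethylsilyloxy)-5-(A–B aryloxy)benzene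
Product: 28 2,3,4-tris(benzyloxy)-6-(A–B aryloxy)phenol (A–B–C phenol)
Conditions: TBAF (1.1 equiv), AcOH (1.1 equiv), THF, 0 °C
Reagents that add atoms: none
Why: Fluoride-mediated cleavage of an aryl silyl ether, buffered so that the electron-rich phenoxide is protonated at once.

**D–G line**

Step 17
Reactants: 29 tert-butyl vinyl ether; 5 dibenzyl squarate
Product: 32 racemic 2,3-bis(benzyloxy)-4-(1-tert-butoxyvinyl)-4-(tert-butyldimethylsilyloxy)cyclobut-2-enone, via vinyllithium 30 (not isolated), via lithium carbinolate 31 (not isolated)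
Conditions: 29 (1.3 equiv), t-BuLi (1.0 equiv), THF–pentane, −78 to 0 °C; 5 (1.0 equiv), THF, −78 °C; TBSOTf (1.3 equiv), −78 to −30 °C; Et3N, aq. NaHCO3
Reagents that add atoms: TBSOTf CC(C)(C)[Si](C)(C)OS(=O)(=O)C(F)(F)F
Why: α-Lithiation of an alkyl vinyl ether, 1,2-addition to one of the two equivalent squarate carbonyls and O-silylation in the same flask, so the new quaternary stereocentre forms as a racemate that is lost in step 18.

Step 18
Reactants: 32 racemic 2,3-bis(benzyloxy)-4-(1-tert-butoxyvinyl)-4-(tert-butyldimethylsilyloxy)cyclobut-2-enone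
Product: 35 2,3-bis(benzyloxy)-5-tert-butoxy-4-(tert-butyldimethylsilyloxy)phenol, via dienylketene 33 (not isolated), via cyclohexadienone 34 (not isolated)
Conditions: toluene (0.02 M, degassed, base-washed glassware), 110 °C
Reagents that add atoms: none
Why: The same thermal 4π ring opening and 6π electrocyclisation of a 4-alkenyl-4-silyloxycyclobutenone as in step 14, here with a plain 1-alkoxyvinyl group, closes ring E with its C1 oxygen as an acid-labile tert-butyl ether, its C3 oxygen free and its C6 oxygen silylated.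

Step 19
Reactants: 35 2,3-bis(benzyloxy)-5-tert-butoxy-4-(tert-butyldimethylsilyloxy)phenol
Product: 36 1,2,3-tris(benzyloxy)-5-tert-butoxy-4-(tert-butyldimethylsilyloxy)benzene
Conditions: BnBr (1.3 equiv), K2CO3 (2 equiv), dry acetone, 50 °C
Reagents that add atoms: benzyl bromide BrCc1ccccc1
Why: Williamson ether synthesis on the single free phenol under conditions that leave the hindered silyl ether and the tert-butyl ether intact.

Step 20
Reactants: 36 1,2,3-tris(benzyloxy)-5-tert-butoxy-4-(tert-butyldimethylsilyloxy)benzene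
Product: 37 2,3,4-tris(benzyloxy)-6-tert-butoxyphenol
Conditions: TBAF (1.1 equiv), AcOH (1.1 equiv), THF, 0 °C
Reagents that add atoms: none
Why: Fluoride-mediated desilylation frees the ring E C6 phenol while the benzyl and tert-butyl ethers are inert to fluoride.

Step 21
Reactants: 37 2,3,4-tris(benzyloxy)-6-tert-butoxyphenol; 2 4-bromo-2,6-bis(benzyloxy)benzaldehyde
Product: 38 2,6-bis(benzyloxy)-4-[2,3,4-tris(benzyloxy)-6-tert-butoxyphenoxy]benzaldehyde
Conditions: CuI (10 mol %), picolinic acid (20 mol %), K3PO4 (2 equiv), DMSO, 95 °C, argon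
Reagents that add atoms: none
Why: Ullmann-type copper-catalysed etherification of a di-ortho-substituted phenol with a bromide that is unhindered and activated by its para formyl group.

Step 22
Reactants: 38 2,6-bis(benzyloxy)-4-[2,3,4-tris(benzyloxy)-6-tert-butoxyphenoxy]benzaldehyde
Product: 40 2,6-bis(benzyloxy)-4-[2,3,4-tris(benzyloxy)-6-tert-butoxyphenoxy]phenol, via aryl formate 39 (not isolated)
Conditions: mCPBA (1.2 equiv), CH2Cl2, 0 °C to rt; aqueous wash; then K2CO3 (cat.), MeOH–THF, rt, argon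
Reagents that add atoms: mCPBA OOC(=O)c1cccc(Cl)c1
Why: Baeyer–Villiger oxidation with aryl migration and formate methanolysis delivers the ring F C4 phenol.

Step 23
Reactants: 40 2,6-bis(benzyloxy)-4-[2,3,4-tris(benzyloxy)-6-tert-butoxyphenoxy]phenol; 8 1,2,3-tris(benzyloxy)-5-iodobenzene
Product: 41 E–F–G trimer tert-butyl ether (ring E C1–O-tert-butyl, eight benzyl ethers)
Conditions: CuI (10 mol %), picolinic acid (20 mol %), K3PO4 (2 equiv), DMSO, 90 °C, argon
Reagents that add atoms: none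
Why: Ullmann-type copper-catalysed coupling of a 2,6-dialkoxyphenol with an aryl iodide that has no ortho substituents, the pairing for which this catalyst system is known to tolerate hindered phenols.

Step 24
Reactants: 41 E–F–G trimer tert-butyl ether
Product: 42 3,4,5-tris(benzyloxy)-2-{3,5-bis(benzyloxy)-4-[3,4,5-tris(benzyloxy)phenoxy]phenoxy}phenol (E–F–G phenol)
Conditions: TFA–CH2Cl2 (1:5), 0 °C
Reagents that add atoms: none
Why: Acidolysis of an aryl tert-butyl ether through the tert-butyl cation, which at 0 °C is far faster than cleavage of benzyl aryl ethers.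

Step 25
Reactants: 42 E–F–G phenol; 3 2-(benzyloxy)-4-bromo-6-fluorobenzaldehyde
Product: 43 2-(benzyloxy)-4-bromo-6-(E–F–G aryloxy)benzaldehyde (D–G tetramer)
Conditions: K2CO3 (2 equiv), DMF, 90 °C
Reagents that add atoms: none
Why: Nucleophilic aromatic substitution of the fluoride ortho to the formyl group, which is displaced much faster than the para bromide and so sets the ring D C5–O–ring E C1 ether with the bromide kept.

**Union and endgame**

Step 26
Reactants: 28 A–B–C phenol; 43 D–G tetramer bromo aldehyde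
Product: 44 heptamer aldehyde (seventeen benzyl ethers, formyl group on ring D C4)
Conditions: CuI (20 mol %), picolinic acid (40 mol %), K3PO4 (2.5 equiv), DMSO–toluene (3:1), 100 °C, argon
Reagents that add atoms: none
Why: Ullmann-type copper-catalysed arylation of the hindered ring C C6 phenol, in which all the steric load lies on the phenol because the bromide has two ortho hydrogens and is made electron-poor by its para formyl group.

Step 27
Reactants: 44 heptamer aldehyde
Product: 46 heptamer with free ring D C4 phenol, via aryl formate 45 (not isolated)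
Conditions: mCPBA (1.2 equiv), CH2Cl2, 0 °C to rt; aqueous wash; then K2CO3 (cat.), MeOH–THF, rt, argon
Reagents that add atoms: mCPBA OOC(=O)c1cccc(Cl)c1
Why: Baeyer–Villiger oxidation of the 2,6-dioxygenated 4-aryloxybenzaldehyde with aryl migration, then formate methanolysis, converts the spent activating group into the last missing oxygen.

Step 28
Reactants: 46 heptamer with free ring D C4 phenol
Product: 47 CNP0130704.0 (target)
Conditions: H2 (1 atm), Pd(OH)2/C, THF–MeOH (1:1), rt; filtration and concentration under argon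
Reagents that add atoms: none
Why: Catalytic hydrogenolysis cleaves all seventeen benzyl aryl ethers, while diaryl ethers and the arene rings are inert under these conditions.

**Compound list**

1 | 4-bromo-2,6-difluorobenzaldehyde | O=Cc1c(F)cc(Br)cc1F | starting material
2 | 4-bromo-2,6-bis(benzyloxy)benzaldehyde | O=Cc1c(OCc9ccccc9)cc(Br)cc1OCc9ccccc9 | intermediate
3 | 2-(benzyloxy)-4-bromo-6-fluorobenzaldehyde | O=Cc1c(F)cc(Br)cc1OCc9ccccc9 | intermediate
4 | squaric acid | OC1=C(O)C(=O)C1=O | starting material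
5 | dibenzyl squarate | O=C1C(=O)C(OCc9ccccc9)=C1OCc9ccccc9 | intermediate
6 | 5-iodo-1,2,3-trimethoxybenzene | COc1cc(I)cc(OC)c1OC | starting material
7 | 5-iodobenzene-1,2,3-triol | Oc1cc(I)cc(O)c1O | intermediate
8 | 1,2,3-tris(benzyloxy)-5-iodobenzene | Ic1cc(OCc9ccccc9)c(OCc9ccccc9)c(OCc9ccccc9)c1 | intermediate
9 | 2,4,6-trihydroxybenzaldehyde | O=Cc1c(O)cc(O)cc1O | starting material
10 | 2,4,6-tris(benzyloxy)benzaldehyde | O=Cc1c(OCc9ccccc9)cc(OCc9ccccc9)cc1OCc9ccccc9 | intermediate
11 | 2,4,6-tris(benzyloxy)phenyl formate | O=COc1c(OCc9ccccc9)cc(OCc9ccccc9)cc1OCc9ccccc9 | intermediate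
12 | 2,4,6-tris(benzyloxy)phenol | Oc1c(OCc9ccccc9)cc(OCc9ccccc9)cc1OCc9ccccc9 | intermediate
13 | 2,6-bis(benzyloxy)-4-[2,4,6-tris(benzyloxy)phenoxy]benzaldehyde | O=Cc1c(OCc9ccccc9)cc(Oc2c(OCc9ccccc9)cc(OCc9ccccc9)cc2OCc9ccccc9)cc1OCc9ccccc9 | intermediate
14 | A–B aryl formate | O=COc1c(OCc9ccccc9)cc(Oc2c(OCc9ccccc9)cc(OCc9ccccc9)cc2OCc9ccccc9)cc1OCc9ccccc9 | intermediate
15 | A–B phenol | Oc1c(OCc9ccccc9)cc(Oc2c(OCc9ccccc9)cc(OCc9ccccc9)cc2OCc9ccccc9)cc1OCc9ccccc9 | intermediate
16 | (E)-1,2-dichlorovinyl A–B aryl ether | Cl/C=C(Cl)\Oc1c(OCc9ccccc9)cc(Oc2c(OCc9ccccc9)cc(OCc9ccccc9)cc2OCc9ccccc9)cc1OCc9ccccc9 | intermediate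
17 | chloroethynyl A–B aryl ether | ClC#COc1c(OCc9ccccc9)cc(Oc2c(OCc9ccccc9)cc(OCc9ccccc9)cc2OCc9ccccc9)cc1OCc9ccccc9 | intermediate
18 | lithium (A–B aryloxy)acetylide | [Li]C#COc1c(OCc9ccccc9)cc(Oc2c(OCc9ccccc9)cc(OCc9ccccc9)cc2OCc9ccccc9)cc1OCc9ccccc9 | intermediate
19 | ethynyl A–B aryl ether | C#COc1c(OCc9ccccc9)cc(Oc2c(OCc9ccccc9)cc(OCc9ccccc9)cc2OCc9ccccc9)cc1OCc9ccccc9 | intermediate
20 | 1-(tributylstannyl)vinyl A–B aryl ether | C=C([Sn](CCCC)(CCCC)CCCC)Oc1c(OCc9ccccc9)cc(Oc2c(OCc9ccccc9)cc(OCc9ccccc9)cc2OCc9ccccc9)cc1OCc9ccccc9 | intermediate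
21 | 1-(A–B aryloxy)vinyllithium | [Li]C(=C)Oc1c(OCc9ccccc9)cc(Oc2c(OCc9ccccc9)cc(OCc9ccccc9)cc2OCc9ccccc9)cc1OCc9ccccc9 | intermediate
22 | lithium carbinolate from 21 and 5 (racemic) | [Li]OC1(C(=C)Oc2c(OCc9ccccc9)cc(Oc3c(OCc9ccccc9)cc(OCc9ccccc9)cc3OCc9ccccc9)cc2OCc9ccccc9)C(=O)C(OCc9ccccc9)=C1OCc9ccccc9 | intermediate
23 | 2,3-bis(benzyloxy)-4-(tert-butyldimethylsilyloxy)-4-[1-(A–B aryloxy)vinyl]cyclobut-2-enone (racemic) | C=C(Oc1c(OCc9ccccc9)cc(Oc2c(OCc9ccccc9)cc(OCc9ccccc9)cc2OCc9ccccc9)cc1OCc9ccccc9)C1(O[Si](C)(C)C(C)(C)C)C(=O)C(OCc9ccccc9)=C1OCc9ccccc9 | intermediate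
24 | (Z)-dienylketene from 23 | O=C=C(OCc9ccccc9)/C(OCc9ccccc9)=C(/O[Si](C)(C)C(C)(C)C)C(=C)Oc1c(OCc9ccccc9)cc(Oc2c(OCc9ccccc9)cc(OCc9ccccc9)cc2OCc9ccccc9)cc1OCc9ccccc9 | intermediate
25 | cyclohexa-2,4-dienone tautomer of 26 | O=C1CC(Oc2c(OCc9ccccc9)cc(Oc3c(OCc9ccccc9)cc(OCc9ccccc9)cc3OCc9ccccc9)cc2OCc9ccccc9)=C(O[Si](C)(C)C(C)(C)C)C(OCc9ccccc9)=C1OCc9ccccc9 | intermediate
26 | 2,3-bis(benzyloxy)-4-(tert-butyldimethylsilyloxy)-5-(A–B aryloxy)phenol | Oc1cc(Oc2c(OCc9ccccc9)cc(Oc3c(OCc9ccccc9)cc(OCc9ccccc9)cc3OCc9ccccc9)cc2OCc9ccccc9)c(O[Si](C)(C)C(C)(C)C)c(OCc9ccccc9)c1OCc9ccccc9 | intermediate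
27 | 1,2,3-tris(benzyloxy)-4-(tert-butyldimethylsilyloxy)-5-(A–B aryloxy)benzene | O(Cc9ccccc9)c1cc(Oc2c(OCc9ccccc9)cc(Oc3c(OCc9ccccc9)cc(OCc9ccccc9)cc3OCc9ccccc9)cc2OCc9ccccc9)c(O[Si](C)(C)C(C)(C)C)c(OCc9ccccc9)c1OCc9ccccc9 | intermediate
28 | 2,3,4-tris(benzyloxy)-6-(A–B aryloxy)phenol (A–B–C phenol) | O(Cc9ccccc9)c1cc(Oc2c(OCc9ccccc9)cc(Oc3c(OCc9ccccc9)cc(OCc9ccccc9)cc3OCc9ccccc9)cc2OCc9ccccc9)c(O)c(OCc9ccccc9)c1OCc9ccccc9 | intermediate
29 | tert-butyl vinyl ether | C=COC(C)(C)C | starting material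
30 | 1-tert-butoxyvinyllithium | [Li]C(=C)OC(C)(C)C | intermediate
31 | lithium carbinolate from 30 and 5 (racemic) | [Li]OC1(C(=C)OC(C)(C)C)C(=O)C(OCc9ccccc9)=C1OCc9ccccc9 | intermediate
32 | 2,3-bis(benzyloxy)-4-(1-tert-butoxyvinyl)-4-(tert-butyldimethylsilyloxy)cyclobut-2-enone (racemic) | C=C(OC(C)(C)C)C1(O[Si](C)(C)C(C)(C)C)C(=O)C(OCc9ccccc9)=C1OCc9ccccc9 | intermediate
33 | (Z)-dienylketene from 32 | O=C=C(OCc9ccccc9)/C(OCc9ccccc9)=C(/O[Si](C)(C)C(C)(C)C)C(=C)OC(C)(C)C | intermediate
34 | cyclohexa-2,4-dienone tautomer of 35 | O=C1CC(OC(C)(C)C)=C(O[Si](C)(C)C(C)(C)C)C(OCc9ccccc9)=C1OCc9ccccc9 | intermediate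
35 | 2,3-bis(benzyloxy)-5-tert-butoxy-4-(tert-butyldimethylsilyloxy)phenol | CC(C)(C)Oc1cc(O)c(OCc9ccccc9)c(OCc9ccccc9)c1O[Si](C)(C)C(C)(C)C | intermediate
36 | 1,2,3-tris(benzyloxy)-5-tert-butoxy-4-(tert-butyldimethylsilyloxy)benzene | CC(C)(C)Oc1cc(OCc9ccccc9)c(OCc9ccccc9)c(OCc9ccccc9)c1O[Si](C)(C)C(C)(C)C | intermediate
37 | 2,3,4-tris(benzyloxy)-6-tert-butoxyphenol | CC(C)(C)Oc1cc(OCc9ccccc9)c(OCc9ccccc9)c(OCc9ccccc9)c1O | intermediate
38 | E–F aldehyde | CC(C)(C)Oc1cc(OCc9ccccc9)c(OCc9ccccc9)c(OCc9ccccc9)c1Oc2cc(OCc9ccccc9)c(C=O)c(OCc9ccccc9)c2 | intermediate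
39 | E–F aryl formate | CC(C)(C)Oc1cc(OCc9ccccc9)c(OCc9ccccc9)c(OCc9ccccc9)c1Oc2cc(OCc9ccccc9)c(OC=O)c(OCc9ccccc9)c2 | intermediate
40 | E–F phenol | CC(C)(C)Oc1cc(OCc9ccccc9)c(OCc9ccccc9)c(OCc9ccccc9)c1Oc2cc(OCc9ccccc9)c(O)c(OCc9ccccc9)c2 | intermediate
41 | E–F–G trimer tert-butyl ether | CC(C)(C)Oc1cc(OCc9ccccc9)c(OCc9ccccc9)c(OCc9ccccc9)c1Oc2cc(OCc9ccccc9)c(Oc3cc(OCc9ccccc9)c(OCc9ccccc9)c(OCc9ccccc9)c3)c(OCc9ccccc9)c2 | intermediate
42 | E–F–G phenol | Oc1cc(OCc9ccccc9)c(OCc9ccccc9)c(OCc9ccccc9)c1Oc2cc(OCc9ccccc9)c(Oc3cc(OCc9ccccc9)c(OCc9ccccc9)c(OCc9ccccc9)c3)c(OCc9ccccc9)c2 | intermediate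
43 | 2-(benzyloxy)-4-bromo-6-(E–F–G aryloxy)benzaldehyde (D–G tetramer) | O=Cc1c(OCc9ccccc9)cc(Br)cc1Oc2cc(OCc9ccccc9)c(OCc9ccccc9)c(OCc9ccccc9)c2Oc3cc(OCc9ccccc9)c(Oc4cc(OCc9ccccc9)c(OCc9ccccc9)c(OCc9ccccc9)c4)c(OCc9ccccc9)c3 | intermediate
44 | heptamer aldehyde | O(Cc9ccccc9)c1cc(OCc9ccccc9)c(Oc2cc(OCc9ccccc9)c(Oc3cc(OCc9ccccc9)c(OCc9ccccc9)c(OCc9ccccc9)c3Oc3cc(OCc9ccccc9)c(C=O)c(Oc4cc(OCc9ccccc9)c(OCc9ccccc9)c(OCc9ccccc9)c4Oc4cc(OCc9ccccc9)c(Oc5cc(OCc9ccccc9)c(OCc9ccccc9)c(OCc9ccccc9)c5)c(OCc9ccccc9)c4)c3)c(OCc9ccccc9)c2)c(OCc9ccccc9)c1 | intermediate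
45 | heptamer aryl formate | O(Cc9ccccc9)c1cc(OCc9ccccc9)c(Oc2cc(OCc9ccccc9)c(Oc3cc(OCc9ccccc9)c(OCc9ccccc9)c(OCc9ccccc9)c3Oc3cc(OCc9ccccc9)c(OC=O)c(Oc4cc(OCc9ccccc9)c(OCc9ccccc9)c(OCc9ccccc9)c4Oc4cc(OCc9ccccc9)c(Oc5cc(OCc9ccccc9)c(OCc9ccccc9)c(OCc9ccccc9)c5)c(OCc9ccccc9)c4)c3)c(OCc9ccccc9)c2)c(OCc9ccccc9)c1 | intermediate
46 | heptamer with free ring D C4 phenol | O(Cc9ccccc9)c1cc(OCc9ccccc9)c(Oc2cc(OCc9ccccc9)c(Oc3cc(OCc9ccccc9)c(OCc9ccccc9)c(OCc9ccccc9)c3Oc3cc(OCc9ccccc9)c(O)c(Oc4cc(OCc9ccccc9)c(OCc9ccccc9)c(OCc9ccccc9)c4Oc4cc(OCc9ccccc9)c(Oc5cc(OCc9ccccc9)c(OCc9ccccc9)c(OCc9ccccc9)c5)c(OCc9ccccc9)c4)c3)c(OCc9ccccc9)c2)c(OCc9ccccc9)c1 | intermediate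
47 | CNP0130704.0 | Oc1cc(O)c(Oc2cc(O)c(Oc3cc(O)c(O)c(O)c3Oc3cc(O)c(O)c(Oc4cc(O)c(O)c(O)c4Oc4cc(O)c(Oc5cc(O)c(O)c(O)c5)c(O)c4)c3)c(O)c2)c(O)c1 | target

**Step counts**
- Total step count: 28.
- Longest linear sequence: 14 steps (steps 6 to 16, then 26 to 28, from 2,4,6-trihydroxybenzaldehyde).

**Steps most likely to fail**

1. **Step 14.**
   - Risk: the bulky aryloxy group on the diene may twist the dienylketene out of the s-cis arrangement. The 6π closure would then become slow, and re-closure, ketene oligomerisation or hydrolysis of the acid-labile enol ether could take over.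
   - Fallback: set out from lithium acetylide 18 and change the ring-closing mode.
     - 18 is added to 5 in THF at −78 °C and quenched with aq. NH4Cl. This gives racemic 4-[(A–B aryloxy)ethynyl]-2,3-bis(benzyloxy)-4-hydroxycyclobut-2-enone F2.
     - Heating in p-xylene at 138 °C triggers the known 4-alkynylcyclobutenone-to-quinone rearrangement (enynylketene, diradical closure, hydrogen shift). The product is 2-(A–B aryloxy)-5,6-bis(benzyloxy)-1,4-benzoquinone F3.
     - Na2S2O4 in THF–water reduces it to 2-(A–B aryloxy)-5,6-bis(benzyloxy)benzene-1,4-diol F4.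
     - One equivalent of BnBr with K2CO3 in acetone alkylates the less hindered hydroxyl, the one next to the ring C–H. The route is rejoined at 28.

2. **Step 26.**
   - Risk: steric crowding around the ring C phenoxide may retard C–O bond formation. Hydrodebromination of the tetramer or oxidation of the phenol could then compete at 100 °C.
   - Fallback: set out from 43 and reverse the role of ring D.
     - Miyaura borylation (B2pin2, Pd(dppf)Cl2, KOAc, dioxane, 80 °C) gives the D–G pinacol boronate F5.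
     - NaIO4 and NH4OAc in acetone–water give the D–G boronic acid F6.
     - A room-temperature Chan–Lam oxidative coupling of F6 with 28 follows (Cu(OAc)2, pyridine, 4 Å molecular sieves, CH2Cl2, air). The route is rejoined at 44.

3. **Step 12.**
   - Risk: the bulk of the aryl group may erode the regioselectivity of tin delivery toward the terminal carbon. The stannyl enol ether may also protodestannylate on purification.
   - Fallback: set out from 19 and use ionic Markovnikov addition in place of the metal hydride.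
     - One equivalent of HBr (from TMSBr and MeOH, CH2Cl2, −78 °C) protonates the terminal carbon and gives the 1-bromovinyl A–B aryl ether F1, which is used crude under dry conditions.
     - Bromine–lithium exchange with t-BuLi (2 equiv, THF, −78 °C) rejoins the route at vinyllithium 21.

**Further compounds**

F1 | step 12 | 1-bromovinyl A–B aryl ether | C=C(Br)Oc1c(OCc9ccccc9)cc(Oc2c(OCc9ccccc9)cc(OCc9ccccc9)cc2OCc9ccccc9)cc1OCc9ccccc9
F2 | step 14 | 4-[(A–B aryloxy)ethynyl]-2,3-bis(benzyloxy)-4-hydroxycyclobut-2-enone (racemic) | OC1(C#COc2c(OCc9ccccc9)cc(Oc3c(OCc9ccccc9)cc(OCc9ccccc9)cc3OCc9ccccc9)cc2OCc9ccccc9)C(=O)C(OCc9ccccc9)=C1OCc9ccccc9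
F3 | step 14 | 2-(A–B aryloxy)-5,6-bis(benzyloxy)-1,4-benzoquinone | O=C1C=C(Oc2c(OCc9ccccc9)cc(Oc3c(OCc9ccccc9)cc(OCc9ccccc9)cc3OCc9ccccc9)cc2OCc9ccccc9)C(=O)C(OCc9ccccc9)=C1OCc9ccccc9
F4 | step 14 | 2-(A–B aryloxy)-5,6-bis(benzyloxy)benzene-1,4-diol | Oc1cc(Oc2c(OCc9ccccc9)cc(Oc3c(OCc9ccccc9)cc(OCc9ccccc9)cc3OCc9ccccc9)cc2OCc9ccccc9)c(O)c(OCc9ccccc9)c1OCc9ccccc9
F5 | step 26 | D–G tetramer pinacol boronate | CC6(C)OB(OC6(C)C)c1cc(OCc9ccccc9)c(C=O)c(Oc2cc(OCc9ccccc9)c(OCc9ccccc9)c(OCc9ccccc9)c2Oc3cc(OCc9ccccc9)c(Oc4cc(OCc9ccccc9)c(OCc9ccccc9)c(OCc9ccccc9)c4)c(OCc9ccccc9)c3)c1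
F6 | step 26 | D–G tetramer boronic acid | OB(O)c1cc(OCc9ccccc9)c(C=O)c(Oc2cc(OCc9ccccc9)c(OCc9ccccc9)c(OCc9ccccc9)c2Oc3cc(OCc9ccccc9)c(Oc4cc(OCc9ccccc9)c(OCc9ccccc9)c(OCc9ccccc9)c4)c(OCc9ccccc9)c3)c1
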